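**Retrosynthetic overview**
- The target is traced back to 4'-O-benzylkaempferol 3,7-bis(hydrogen sulfate) (hydrogenolysis), then to 4'-O-benzylkaempferol (sulfation at O3 and O7), then to a flavonol carrying three different protecting groups at O3, O7 and O4'.
- The strategy rests on ring A: a benzene ring fused to the pyranone across C4a–C8a, with a free 5-OH peri to the C4 carbonyl, an oxygen at C7 meta to it, and hydrogens at C6 and C8. This is the resorcinol pattern that a vinylketene and a silyl ynol ether assemble.
- Ring A (bonds C5–C6, C7–C8 and C5–C4a) is disconnected to a pyranonyl diazoketone and (triisopropylsilyloxy)acetylene: Wolff rearrangement, ketene–alkyne [2+2] addition, four-electron ring opening and six-electron ring closure.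
- The diazoketone comes from comenic acid: C6 bromination and Suzuki–Miyaura coupling attach ring B, the enol oxygen (future O3) is masked as a MOM ether, and the acid is converted through its chloride with diazomethane. The alkyne comes from trimethylsilylacetylene.
- Ring order: ring C is bought as the pyranone, ring B is attached by cross-coupling, and ring A is formed last.

Key step: step 9

Remark: the sulfate esters are written as hydrogen sulfates, as in the target; compounds 23 and 24 would be handled as disodium salts and brought into the acid form on a cation-exchange resin, and this counter-ion exchange is not counted as a step.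

**Route**

Step 1
Reactants: 1 comenic acid (5-hydroxy-4-oxo-4H-pyran-2-carboxylic acid)
Product: 2 methyl 5-hydroxy-4-oxo-4H-pyran-2-carboxylate
Conditions: MeOH, H2SO4 (cat.), reflux
Reagents that add atoms: methanol, CO
Why: Fischer esterification of the only carboxylic acid should proceed cleanly because the enolic 5-OH and the pyranone ring are inert to methanolic acid.

Step 2
Reactants: 2 methyl 5-hydroxy-4-oxo-4H-pyran-2-carboxylate
Product: 3 methyl 6-bromo-5-hydroxy-4-oxo-4H-pyran-2-carboxylate
Conditions: NBS, MeCN, 0 °C to rt
Reagents that add atoms: N-bromosuccinimide, O=C1CCC(=O)N1Br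
Why: Electrophilic bromination of the enol should occur at C6, the carbon ortho to the 5-hydroxyl, as in the halogenation of kojic and comenic acid derivatives, while C3 is deactivated by the adjacent ester.

Step 3
Reactants: 3 methyl 6-bromo-5-hydroxy-4-oxo-4H-pyran-2-carboxylate
Product: 4 methyl 6-bromo-5-(methoxymethoxy)-4-oxo-4H-pyran-2-carboxylate
Conditions: MOMCl, i-Pr2NEt, CH2Cl2, 0 °C to rt
Reagents that add atoms: chloromethyl methyl ether, COCCl
Why: O-alkylation of the acidic enol hydroxyl under amine base should give a base-stable acetal that later frees O3 under mild acid.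

Step 4
Reactants: 4 methyl 6-bromo-5-(methoxymethoxy)-4-oxo-4H-pyran-2-carboxylate; 5 4-(benzyloxy)phenylboronic acid
Product: 6 methyl 6-[4-(benzyloxy)phenyl]-5-(methoxymethoxy)-4-oxo-4H-pyran-2-carboxylate
Conditions: Pd(PPh3)4 (5 mol %), K3PO4, 1,4-dioxane, 85 °C
Reagents that add atoms: none
Why: In this Suzuki–Miyaura coupling the C6–Br bond is a vinylogous acyl bromide that should add readily to zerovalent palladium, and the weakly nucleophilic phosphate base in dioxane should spare the methyl ester and the pyranone ring.

Step 5
Reactants: 6 methyl 6-[4-(benzyloxy)phenyl]-5-(methoxymethoxy)-4-oxo-4H-pyran-2-carboxylate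
Product: 7 6-[4-(benzyloxy)phenyl]-5-(methoxymethoxy)-4-oxo-4H-pyran-2-carboxylic acid
Conditions: LiOH, THF/H2O, 0 °C; then 1 M HCl to pH 3, 0 °C
Reagents that add atoms: lithium hydroxide, [Li+].[OH-]
Why: Saponification of the activated pyranone-2-carboxylate should be fast at 0 °C with about one equivalent of hydroxide, which leaves the pyranone and both ethers intact, and cold acidification only to pH 3 keeps the MOM acetal.

Step 6
Reactants: 7 6-[4-(benzyloxy)phenyl]-5-(methoxymethoxy)-4-oxo-4H-pyran-2-carboxylic acid
Product: 9 2-diazo-1-{6-[4-(benzyloxy)phenyl]-5-(methoxymethoxy)-4-oxo-4H-pyran-2-yl}ethanone, via pyranone-2-carbonyl chloride 8 (not isolated)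
Conditions: Me2C=C(Cl)NMe2, CH2Cl2, 0 °C to rt; then CH2N2 (3 equiv), Et2O, 0 °C
Reagents that add atoms: 1-chloro-N,N,2-trimethylprop-1-en-1-amine, CC(C)=C(Cl)N(C)C (chlorine of 8 only); diazomethane, C=[N+]=[N-]
Why: The α-chloroenamine should form the acid chloride under neutral conditions without free HCl, so the MOM ether survives, and acylation of diazomethane (first stage of the Arndt–Eistert sequence) should give the diazoketone with excess diazomethane removing HCl as chloromethane; by analogy with chromone-2-carbonyl chlorides the pyranone double bond should not act as a dipolarophile at 0 °C.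

Step 7
Reactants: 10 trimethylsilylacetylene
Product: 13 1-(triisopropylsilyloxy)-2-(trimethylsilyl)ethyne, via lithium (trimethylsilyl)acetylide 11 (not isolated), via lithium 2-(trimethylsilyl)ethynolate 12 (not isolated)
Conditions: n-BuLi, THF, −78 °C; t-BuOOLi (from t-BuOOH, LiN(SiMe3)2), −78 to 0 °C; i-Pr3SiOTf, −78 to 0 °C
Reagents that add atoms: n-butyllithium, [Li]CCCC (lithium of 11 and 12 only); lithium tert-butyl peroxide, [Li+].[O-]OC(C)(C)C; triisopropylsilyl trifluoromethanesulfonate, CC(C)[Si](OS(=O)(=O)C(F)(F)F)(C(C)C)C(C)C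
Why: Electrophilic oxidation of the lithium acetylide by the peroxide oxygen should give the lithium ynolate, which the bulky, hard silyl triflate should silylate on oxygen and not on carbon.

Step 8
Reactants: 13 1-(triisopropylsilyloxy)-2-(trimethylsilyl)ethyne
Product: 15 (triisopropylsilyloxy)acetylene, via lithium (triisopropylsilyloxy)acetylide 14 (not isolated)
Conditions: MeLi·LiBr, THF, −20 to 0 °C; then sat. aq. NH4Cl, −78 °C
Reagents that add atoms: methyllithium, [Li]C (lithium of 14 only)
Why: Methyllithium should cleave the unhindered C(sp)–SiMe3 bond far faster than it attacks the shielded triisopropylsilyl ether, and buffered protonation of the acetylide at low temperature should release the terminal siloxyalkyne without acid-induced hydration.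

Step 9
Reactants: 9 2-diazo-1-{6-[4-(benzyloxy)phenyl]-5-(methoxymethoxy)-4-oxo-4H-pyran-2-yl}ethanone; 15 (triisopropylsilyloxy)acetylene
Product: 20 4'-O-benzyl-3-O-(methoxymethyl)-7-O-(triisopropylsilyl)kaempferol, via pyranonylketene 16 (not isolated), via silyloxycyclobutenone 17 (not isolated), via dienylketene 18 (not isolated), via cyclohexadienone tautomer 19 (not isolated)
Conditions: 15 (3 equiv), hν (440 nm LED), ClCH2CH2Cl, degassed, rt; then 80 °C
Reagents that add atoms: none
Why: Light in the n–π* band of the diazoketone should expel N2 with shift of the pyranonyl group to the carbene carbon (photochemical Wolff rearrangement), giving ketene 16 whose CH carbon becomes C8 and whose carbonyl carbon becomes C5; the electron-poor ketene then undergoes polarity-matched [2+2] addition with ynol ether 15, the nucleophilic CH terminus bonding to the ketene carbonyl carbon (C5–C6) and the silyloxy carbon to the ketene CH (C7–C8), to give cyclobutenone 17. On warming, 17 should open reversibly by conrotatory four-electron electrocyclic cleavage of the C5–C8 bond to dienylketene 18, of which only the isomer with ketene and pyranone cis can close. Ring A is closed by a thermal disrotatory six-electron electrocyclisation that joins C5 to C4a of the pyranone double bond, and dienone 19, whose C4a–H lies between two carbonyl groups, tautomerises to the phenol, so that the ketene oxygen ends as the chelated 5-OH and O7 arrives as a silyl ether. The closest known reaction type is the second-generation Danheiser benzannulation of aryl, heteroaryl and alkenyl α-diazo ketones with silyloxyalkynes. No stereocentre remains, the sp3 centres of 17 and 19 being transient and racemic. The step needs the silyloxy group meta to the new hydroxyl and closure at C4a, which the ketene and ynol ether polarity and the attachment of the ketene chain at C8a (whose only other ring neighbour is O1) secure; it also needs the diazoketone to be the only absorber, which 440 nm light should ensure because the aryl-pyranone and the flavone product absorb at shorter wavelength, while excess 15 keeps the ketene from acylating the product.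

Step 10
Reactants: 20 4'-O-benzyl-3-O-(methoxymethyl)-7-O-(triisopropylsilyl)kaempferol
Product: 21 4'-O-benzyl-3-O-(methoxymethyl)kaempferol
Conditions: Bu4NF, AcOH, THF, 0 °C
Reagents that add atoms: none
Why: Fluoride-driven Si–O cleavage should be fast for the silyl ether of the acidic 7-phenol, and the acetic acid buffer keeps the MOM and benzyl ethers and the flavone untouched.

Step 11
Reactants: 21 4'-O-benzyl-3-O-(methoxymethyl)kaempferol
Product: 22 4'-O-benzylkaempferol
Conditions: HCl, MeOH, 45 °C
Reagents that add atoms: none
Why: Acid-catalysed transacetalisation of the MOM ether to methanol should release the 3-OH, while the benzyl aryl ether is stable to methanolic HCl at this temperature.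

Step 12
Reactants: 22 4'-O-benzylkaempferol
Product: 23 4'-O-benzylkaempferol 3,7-bis(hydrogen sulfate)
Conditions: SO3·pyridine (8 equiv), pyridine, rt to 40 °C; aq. NaHCO3 work-up
Reagents that add atoms: sulfur trioxide–pyridine complex, [O-]S(=O)(=O)[n+]1ccccc1
Why: O-sulfation with the SO3–amine complex should take the acidic 7-OH and the 3-OH, whereas the 5-OH is held in a strong hydrogen bond to the C4 carbonyl and is the least nucleophilic hydroxyl of a flavonol, and O4' is blocked as the benzyl ether.

Step 13
Reactants: 23 4'-O-benzylkaempferol 3,7-bis(hydrogen sulfate)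
Product: 24 kaempferol 3,7-di-O-sulfate
Conditions: H2 (1 atm), Pd/C, MeOH/H2O, rt
Reagents that add atoms: none
Why: Catalytic hydrogenolysis of the benzyl aryl ether is neutral and should be tolerated by aryl sulfate monoester salts, and the tetrasubstituted C2=C3 bond of the flavone should not be reduced at 1 atm.

**Compound list**
1 | comenic acid (5-hydroxy-4-oxo-4H-pyran-2-carboxylic acid) | O=C(O)c1cc(=O)c(O)co1 | starting material
2 | methyl 5-hydroxy-4-oxo-4H-pyran-2-carboxylate | COC(=O)c1cc(=O)c(O)co1 | intermediate
3 | methyl 6-bromo-5-hydroxy-4-oxo-4H-pyran-2-carboxylate | COC(=O)c1cc(=O)c(O)c(Br)o1 | intermediate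
4 | methyl 6-bromo-5-(methoxymethoxy)-4-oxo-4H-pyran-2-carboxylate | COC(=O)c1cc(=O)c(OCOC)c(Br)o1 | intermediate
5 | 4-(benzyloxy)phenylboronic acid | OB(O)c1ccc(OCc2ccccc2)cc1 | starting material
6 | methyl 6-[4-(benzyloxy)phenyl]-5-(methoxymethoxy)-4-oxo-4H-pyran-2-carboxylate | COC(=O)c1cc(=O)c(OCOC)c(-c2ccc(OCc3ccccc3)cc2)o1 | intermediate
7 | 6-[4-(benzyloxy)phenyl]-5-(methoxymethoxy)-4-oxo-4H-pyran-2-carboxylic acid | OC(=O)c1cc(=O)c(OCOC)c(-c2ccc(OCc3ccccc3)cc2)o1 | intermediate
8 | 6-[4-(benzyloxy)phenyl]-5-(methoxymethoxy)-4-oxo-4H-pyran-2-carbonyl chloride (not isolated) | ClC(=O)c1cc(=O)c(OCOC)c(-c2ccc(OCc3ccccc3)cc2)o1 | intermediate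
9 | 2-diazo-1-{6-[4-(benzyloxy)phenyl]-5-(methoxymethoxy)-4-oxo-4H-pyran-2-yl}ethanone | [N-]=[N+]=CC(=O)c1cc(=O)c(OCOC)c(-c2ccc(OCc3ccccc3)cc2)o1 | intermediate
10 | trimethylsilylacetylene | C#C[Si](C)(C)C | starting material
11 | lithium (trimethylsilyl)acetylide (not isolated) | [Li]C#C[Si](C)(C)C | intermediate
12 | lithium 2-(trimethylsilyl)ethynolate (not isolated) | [Li+].[O-]C#C[Si](C)(C)C | intermediate
13 | 1-(triisopropylsilyloxy)-2-(trimethylsilyl)ethyne | CC(C)[Si](OC#C[Si](C)(C)C)(C(C)C)C(C)C | intermediate
14 | lithium (triisopropylsilyloxy)acetylide (not isolated) | [Li]C#CO[Si](C(C)C)(C(C)C)C(C)C | intermediate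
15 | (triisopropylsilyloxy)acetylene | C#CO[Si](C(C)C)(C(C)C)C(C)C | intermediate
16 | {6-[4-(benzyloxy)phenyl]-5-(methoxymethoxy)-4-oxo-4H-pyran-2-yl}ketene (not isolated) | O=C=Cc1cc(=O)c(OCOC)c(-c2ccc(OCc3ccccc3)cc2)o1 | intermediate
17 | 4-{6-[4-(benzyloxy)phenyl]-5-(methoxymethoxy)-4-oxo-4H-pyran-2-yl}-3-(triisopropylsilyloxy)cyclobut-2-en-1-one (racemic, not isolated) | O=C1C=C(O[Si](C(C)C)(C(C)C)C(C)C)C1c1cc(=O)c(OCOC)c(-c2ccc(OCc3ccccc3)cc2)o1 | intermediate
18 | 4-{6-[4-(benzyloxy)phenyl]-5-(methoxymethoxy)-4-oxo-4H-pyran-2-yl}-3-(triisopropylsilyloxy)buta-1,3-dien-1-one, ketene and pyranone cis across C3=C4 (not isolated) | O=C=C/C(O[Si](C(C)C)(C(C)C)C(C)C)=C\c1cc(=O)c(OCOC)c(-c2ccc(OCc3ccccc3)cc2)o1 | intermediate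
19 | 2-[4-(benzyloxy)phenyl]-3-(methoxymethoxy)-7-(triisopropylsilyloxy)-4aH-chromene-4,5-dione, keto tautomer of 20 (racemic, not isolated) | O=C1C=C(O[Si](C(C)C)(C(C)C)C(C)C)C=C2OC(-c3ccc(OCc4ccccc4)cc3)=C(OCOC)C(=O)C12 | intermediate
20 | 4'-O-benzyl-3-O-(methoxymethyl)-7-O-(triisopropylsilyl)kaempferol | O=c1c(OCOC)c(-c2ccc(OCc3ccccc3)cc2)oc2cc(O[Si](C(C)C)(C(C)C)C(C)C)cc(O)c12 | intermediate
21 | 4'-O-benzyl-3-O-(methoxymethyl)kaempferol | O=c1c(OCOC)c(-c2ccc(OCc3ccccc3)cc2)oc2cc(O)cc(O)c12 | intermediate
22 | 4'-O-benzylkaempferol | O=c1c(O)c(-c2ccc(OCc3ccccc3)cc2)oc2cc(O)cc(O)c12 | intermediate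
23 | 4'-O-benzylkaempferol 3,7-bis(hydrogen sulfate) | O=c1c(OS(=O)(=O)O)c(-c2ccc(OCc3ccccc3)cc2)oc2cc(OS(=O)(=O)O)cc(O)c12 | intermediate
24 | kaempferol 3,7-di-O-sulfate | O=c1c(OS(=O)(=O)O)c(-c2ccc(O)cc2)oc2cc(OS(=O)(=O)O)cc(O)c12 | target

**Step count and risks**

Total step count: 13. Longest linear sequence: 11 steps (steps 1–6 and 9–13); the alkyne branch (steps 7–8) joins at step 9.

Steps most likely to fail:

1. Step 9. Competing light absorption and photodecomposition of the aryl-pyranone or flavone chromophores, or loss of the ketene by dimerisation and by reaction with unchanged diazoketone before the alkyne captures it, could keep the cascade from reaching the cyclobutenone. The fallback generates the same ketene in the dark and sets out from diazoketone 9. Silver-catalysed Wolff rearrangement with water capture (PhCO2Ag cat., Et3N, THF/H2O, rt, dark) would give {6-[4-(benzyloxy)phenyl]-5-(methoxymethoxy)-4-oxo-4H-pyran-2-yl}acetic acid F1, kept cold to avoid decarboxylation. Me2C=C(Cl)NMe2 in CH2Cl2 would convert it into the corresponding acetyl chloride F2. Slow addition of Et3N to F2 and alkyne 15 in toluene at rt would form ketene 16 by dehydrochlorination and trap it as cyclobutenone 17, and heating at 80 °C would then carry 17 on to 20, where the route is rejoined.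

2. Step 8. Attack of methyllithium or of the liberated acetylide on the silyl ether, migration of silicon from oxygen to carbon in acetylide 14, or loss of the volatile, acid-sensitive terminal siloxyalkyne on isolation could prevent the C-desilylation. The fallback leaves the carbon-bound silyl group in place and sets out from alkyne 13. Irradiation of 9 with 13 under the conditions of step 9 would proceed through ketene 16 to 4'-O-benzyl-3-O-(methoxymethyl)-7-O-(triisopropylsilyl)-6-(trimethylsilyl)kaempferol F3, the silicon-bearing alkyne carbon being the nucleophilic terminus. Bu4NF/AcOH in THF would give 4'-O-benzyl-3-O-(methoxymethyl)-6-(trimethylsilyl)kaempferol F4. HCl in MeOH would then remove the MOM group and, by ipso-protonation at C6 between the two hydroxyls, the aryl silyl group, rejoining the route at 22.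

3. Step 12. Incomplete sulfation of the hindered 3-hydroxyl, over-sulfation at O5 under forcing conditions, or hydrolytic loss of the 3-O-sulfate during isolation of the polar salt could prevent a clean di-sulfation. The fallback installs the sulfates as neutral, chromatographable diesters and sets out from 22. Cl3CCH2OSO2Cl (2.2 equiv), Et3N and DMAP in THF would give 4'-O-benzylkaempferol 3,7-bis(2,2,2-trichloroethyl sulfate) F5, which can be purified on silica. Reductive removal of the trichloroethyl groups with Zn and HCO2NH4 in MeOH would then return the route to 23.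

Further compounds
F1 | step 9 | {6-[4-(benzyloxy)phenyl]-5-(methoxymethoxy)-4-oxo-4H-pyran-2-yl}acetic acid | OC(=O)Cc1cc(=O)c(OCOC)c(-c2ccc(OCc3ccccc3)cc2)o1
F2 | step 9 | {6-[4-(benzyloxy)phenyl]-5-(methoxymethoxy)-4-oxo-4H-pyran-2-yl}acetyl chloride | ClC(=O)Cc1cc(=O)c(OCOC)c(-c2ccc(OCc3ccccc3)cc2)o1
F3 | step 8 | 4'-O-benzyl-3-O-(methoxymethyl)-7-O-(triisopropylsilyl)-6-(trimethylsilyl)kaempferol | O=c1c(OCOC)c(-c2ccc(OCc3ccccc3)cc2)oc2cc(O[Si](C(C)C)(C(C)C)C(C)C)c([Si](C)(C)C)c(O)c12
F4 | step 8 | 4'-O-benzyl-3-O-(methoxymethyl)-6-(trimethylsilyl)kaempferol | O=c1c(OCOC)c(-c2ccc(OCc3ccccc3)cc2)oc2cc(O)c([Si](C)(C)C)c(O)c12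
F5 | step 12 | 4'-O-benzylkaempferol 3,7-bis(2,2,2-trichloroethyl sulfate) | O=c1c(OS(=O)(=O)OCC(Cl)(Cl)Cl)c(-c2ccc(OCc3ccccc3)cc2)oc2cc(OS(=O)(=O)OCC(Cl)(Cl)Cl)cc(O)c12
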